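The 3(2H)-furanone (ring O, quaternary C10, ketone C1, C2H, C3; germacrane numbering) is opened at its O–C3 bond: the oxygen on C10 and C3 are 1,4-related across the C1 carbonyl, so the ring is the cycloisomer of a cyclic α′-hydroxy ynone. The key step oxidises a macrocyclic propargylic diol and closes the furanone by gold-catalysed transannular 5-endo-dig addition, turning the strained C2≡C3 bond of a ten-membered cycloalkyne into the oxygen-bridged bicycle in one operation. The precursor, with the trans α-methylene lactone in place, comes from (R)-citramalic acid, an acrylate unit allylated twice at C7 and (Z)-3-methylpent-2-en-4-yn-1-ol; its carbocycle is closed by Nozaki–Hiyama–Kishi alkynylation.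

Key step: step 12

Remark: germacrane numbering is used for all intermediates (C4(Me)=C5, C6 carries the ester oxygen, C8 the lactone oxygen, C9 is the CH2, C11–C13 are the α-methylene lactone carbons); compounds 1, 4, 9 and 20 are taken as purchasable.

Step 1
Reactants: 1 (R)-citramalic acid
Product: 2 (2R)-2-methylbutane-1,2,4-triol
Conditions: BH3·SMe2, B(OMe)3, THF, 0 °C to rt; MeOH
Reagents that add atoms: none
Why: Borane reduces both carboxylic acids to primary alcohols (acid-to-alcohol reduction) and leaves the tertiary carbinol carbon, the future C10, untouched, so its R configuration is taken from the chiral pool.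

Step 2
Reactants: 2 (2R)-2-methylbutane-1,2,4-triol
Product: 3 2-[(4R)-2,2,4-trimethyl-1,3-dioxolan-4-yl]ethan-1-ol
Conditions: Me2C(OMe)2, TsOH·H2O (cat.), acetone, rt
Reagents that add atoms: 2,2-dimethoxypropane, COC(C)(C)OC
Why: Acid-catalysed acetonide formation under thermodynamic control selects the five-membered dioxolane of the 1,2-diol (C1 and C10 oxygens) over the 1,3-dioxane that would carry an axial methyl group, leaving the C8 alcohol free.

Step 3
Reactants: 3 2-[(4R)-2,2,4-trimethyl-1,3-dioxolan-4-yl]ethan-1-ol; 4 methyl 2-{[(tert-butoxycarbonyl)oxy]methyl}prop-2-enoate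
Product: 6 (5R)-3-methylidene-5-{[(4R)-2,2,4-trimethyl-1,3-dioxolan-4-yl]methyl}oxolan-2-one, via hydroxy ester 5 (not isolated)
Conditions: [Ir(cod)Cl]2 (cat.), (R)-SEGPHOS, 4-cyano-3-nitrobenzoic acid, Cs2CO3 (cat.), THF, 60 °C
Reagents that add atoms: none
Why: Iridium-catalysed transfer-hydrogenative 2-(alkoxycarbonyl)allylation from the alcohol oxidation level (dehydrogenation to the aldehyde, addition of the allyliridium species, lactonisation in the flask) builds the α-methylene lactone, and C8 is set by catalyst control, the ligand antipode being the one that gives the (5R)-lactone (the other antipode is used should the facial sense prove opposite).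

Step 4
Reactants: 6 (5R)-3-methylidene-5-{[(4R)-2,2,4-trimethyl-1,3-dioxolan-4-yl]methyl}oxolan-2-one
Product: 8 (5S)-3-(bromomethyl)-5-{[(4R)-2,2,4-trimethyl-1,3-dioxolan-4-yl]methyl}furan-2(5H)-one, via dibromide 7 (not isolated)
Conditions: Br2, CH2Cl2, 0 °C; then Et3N, 0 °C
Reagents that add atoms: bromine, BrBr
Why: Bromine adds to the exocyclic alkene and triethylamine removes HBr across C11–C7 to give the conjugated endocyclic butenolide (bromination–dehydrobromination), a sequence that does not touch C8 and uses a base too weak to enolise the butenolide at 0 °C.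

Step 5
Reactants: 9 (2Z)-3-methylpent-2-en-4-yn-1-ol
Product: 10 (2Z)-3-methylpent-2-en-4-ynal
Conditions: MnO2, CH2Cl2, rt
Reagents that add atoms: none
Why: Heterogeneous MnO2 oxidation of the allylic alcohol is neutral and is expected to keep the Z geometry that becomes the C4=C5 bond.

Step 6
Reactants: 8 (5S)-3-(bromomethyl)-5-{[(4R)-2,2,4-trimethyl-1,3-dioxolan-4-yl]methyl}furan-2(5H)-one; 10 (2Z)-3-methylpent-2-en-4-ynal
Product: 11 (4S,5S)-4-[(1R,2Z)-1-hydroxy-3-methylpent-2-en-4-yn-1-yl]-3-methylidene-5-{[(4R)-2,2,4-trimethyl-1,3-dioxolan-4-yl]methyl}oxolan-2-one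
Conditions: In powder, THF/H2O (1:1), rt
Reagents that add atoms: none
Why: Indium-mediated Barbier allylation, in which the allylindium formed from 8 adds through C7 with allylic transposition and so restores the exocyclic methylene; in the Zimmerman–Traxler chair the ring holds C8 trans to the CH2–In carbon, so C8 and the aldehyde residue are both equatorial (C6–OH anti to C8), and the aldehyde approaches C7 on the face opposite the C8 side chain (trans lactone), which together should set C6 and C7 as in the target.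

Step 7
Reactants: 11 (4S,5S)-4-[(1R,2Z)-1-hydroxy-3-methylpent-2-en-4-yn-1-yl]-3-methylidene-5-{[(4R)-2,2,4-trimethyl-1,3-dioxolan-4-yl]methyl}oxolan-2-one
Product: 12 (4R,5S)-4-[(1R,2Z)-1-{[tert-butyl(dimethyl)silyl]oxy}-3-methylpent-2-en-4-yn-1-yl]-3-methylidene-5-{[(4R)-2,2,4-trimethyl-1,3-dioxolan-4-yl]methyl}oxolan-2-one
Conditions: TBSOTf, 2,6-lutidine, CH2Cl2, −78 °C
Reagents that add atoms: tert-butyldimethylsilyl triflate, CC(C)(C)[Si](C)(C)OS(=O)(=O)C(F)(F)F
Why: Silylation of the secondary allylic alcohol (silyl ether protection) blocks C6–OH against the later oxidations and is orthogonal to the acetonide.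

Step 8
Reactants: 12 (4R,5S)-4-[(1R,2Z)-1-{[tert-butyl(dimethyl)silyl]oxy}-3-methylpent-2-en-4-yn-1-yl]-3-methylidene-5-{[(4R)-2,2,4-trimethyl-1,3-dioxolan-4-yl]methyl}oxolan-2-one
Product: 13 (4R,5S)-4-[(1R,2Z)-1-{[tert-butyl(dimethyl)silyl]oxy}-3-methylpent-2-en-4-yn-1-yl]-5-[(2R)-2,3-dihydroxy-2-methylpropyl]-3-methylideneoxolan-2-one
Conditions: CeCl3·7H2O, oxalic acid (cat.), MeCN, rt
Reagents that add atoms: none
Why: Mild Lewis-acid-assisted hydrolysis cleaves the terminal acetonide (acetal hydrolysis) while the secondary silyl ether, the lactone and the enyne are expected to survive.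

Step 9
Reactants: 13 (4R,5S)-4-[(1R,2Z)-1-{[tert-butyl(dimethyl)silyl]oxy}-3-methylpent-2-en-4-yn-1-yl]-5-[(2R)-2,3-dihydroxy-2-methylpropyl]-3-methylideneoxolan-2-one
Product: 14 (4R,5S)-4-[(1R,2Z)-1-{[tert-butyl(dimethyl)silyl]oxy}-5-iodo-3-methylpent-2-en-4-yn-1-yl]-5-[(2R)-2,3-dihydroxy-2-methylpropyl]-3-methylideneoxolan-2-one
Conditions: NIS, AgNO3 (cat.), acetone, rt, dark
Reagents that add atoms: N-iodosuccinimide, O=C1CCC(=O)N1I
Why: Silver-catalysed electrophilic iodination of the terminal alkyne with N-iodosuccinimide gives the 1-iodoalkyne needed for chromium insertion and does not affect the hydroxyl groups.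

Step 10
Reactants: 14 (4R,5S)-4-[(1R,2Z)-1-{[tert-butyl(dimethyl)silyl]oxy}-5-iodo-3-methylpent-2-en-4-yn-1-yl]-5-[(2R)-2,3-dihydroxy-2-methylpropyl]-3-methylideneoxolan-2-one
Product: 15 (2R)-3-{(2S,3R)-3-[(1R,2Z)-1-{[tert-butyl(dimethyl)silyl]oxy}-5-iodo-3-methylpent-2-en-4-yn-1-yl]-4-methylidene-5-oxooxolan-2-yl}-2-hydroxy-2-methylpropanal
Conditions: SO3·pyridine, DMSO, iPr2NEt, CH2Cl2, 0 °C
Reagents that add atoms: none
Why: Parikh–Doering oxidation converts the primary alcohol into the aldehyde without glycol cleavage, the tertiary C10 hydroxyl being inert and the aldehyde, which has no α-hydrogen, being used at once.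

Step 11
Reactants: 15 (2R)-3-{(2S,3R)-3-[(1R,2Z)-1-{[tert-butyl(dimethyl)silyl]oxy}-5-iodo-3-methylpent-2-en-4-yn-1-yl]-4-methylidene-5-oxooxolan-2-yl}-2-hydroxy-2-methylpropanal
Product: 16 ten-membered cycloalkyne diol (6R,7R,8S,10R; both C1 epimers): carbocycle C1–C10 with 1-OH; 10-OH; 10-Me; C2≡C3; (4Z)-C4(Me)=C5; 6-OTBS; trans-fused 8,12-α-methylene-γ-lactone
Conditions: CrCl2 (excess), NiCl2 (cat.), THF, rt, slow addition to high dilution
Reagents that add atoms: none
Why: Nozaki–Hiyama–Kishi reaction in which divalent chromium inserts into the C(sp)–I bond and the alkynylchromium species adds to the aldehyde under high dilution to close the ten-membered carbocycle, a closure type known for strained cycloalkynols, and the new C1 carbinol centre needs no control because it is oxidised in step 12.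

Step 12
Reactants: 16 ten-membered cycloalkyne diol (both C1 epimers)
Product: 18 macrocyclic furanone silyl ether (6-O-TBS derivative of the tricyclic core of 22; 6R,7R,8S,10R), via hydroxy ynone 17 (not isolated)
Conditions: Dess–Martin periodinane, CH2Cl2, 0 °C; then Ph3PAuNTf2 (5 mol%), rt
Reagents that add atoms: none
Why: Dess–Martin oxidation of the only oxidisable hydroxyl (C1–OH; C10–OH is tertiary, C6–O is silylated) gives the cyclic α′-hydroxy ynone 17, in which the C10 oxygen and C3 are 1,4-related through the C1 carbonyl. The cationic monovalent gold complex coordinates the bent, electron-poor C2≡C3 bond, the C10 hydroxyl adds anti to gold at C3 (the β-carbon of the ynone), and protodeauration by the acetic acid left from the oxidation places the hydrogen on C2. The closest known reaction type is the gold-catalysed cycloisomerisation of acyclic α′-hydroxy ynones to 3(2H)-furanones, run here transannularly. The furanone ring (O, C10, C1, C2, C3) closes in the 5-endo-dig mode, which converts the ten-membered cycloalkyne into the 11-oxabicyclo[6.2.1]undecane core and releases its strain. No stereocentre is created, since C10 comes from 1 and the ring fixes O and C1 cis on the new C2=C3 bond. The step needs O-attack at C3 and not at C2 and no reaction at the other π-systems; the polarisation of the ynone and the disfavoured 4-exo alternative should secure the first, the preference of gold for the alkyne the second.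

Step 13
Reactants: 18 macrocyclic furanone silyl ether
Product: 19 macrocyclic furanone alcohol (6-hydroxy tricyclic core; 6R,7S,8S,10R by the sequence rule, same spatial arrangement as in 22)
Conditions: HF·pyridine, pyridine, THF, 0 °C to rt
Reagents that add atoms: none
Why: Fluoride-mediated desilylation with buffered HF·pyridine frees C6–OH under non-basic conditions that spare the α-methylene lactone and the vinylogous ester.

Step 14
Reactants: 20 methyl (2S)-2-methyloxirane-2-carboxylate
Product: 21 potassium (2S)-2-methyloxirane-2-carboxylate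
Conditions: KOH (1 equiv), EtOH, 0 °C
Reagents that add atoms: potassium hydroxide, [K+].[OH-]
Why: Cold saponification of the glycidic ester with one equivalent of KOH gives the stable potassium carboxylate without opening the epoxide, so the S centre of 20 is carried over unchanged.

Step 15
Reactants: 19 macrocyclic furanone alcohol; 21 potassium (2S)-2-methyloxirane-2-carboxylate
Product: 22 CNP0321429.1 (6R,7R,8S,10R; 2′S)
Conditions: 2,4,6-Cl3C6H2COCl, Et3N, DMAP, toluene, rt
Reagents that add atoms: none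
Why: Yamaguchi esterification via the mixed 2,4,6-trichlorobenzoic anhydride acylates the only free hydroxyl (C6–OH) with retention at C6 and at the epoxide carbon.

Compound list

1 | (R)-citramalic acid, (2R)-2-hydroxy-2-methylbutanedioic acid | OC(=O)C[C@@](C)(O)C(=O)O | starting material
2 | (2R)-2-methylbutane-1,2,4-triol | OCC[C@@](C)(O)CO | intermediate
3 | 2-[(4R)-2,2,4-trimethyl-1,3-dioxolan-4-yl]ethan-1-ol | OCC[C@@]1(C)OC(C)(C)OC1 | intermediate
4 | methyl 2-{[(tert-butoxycarbonyl)oxy]methyl}prop-2-enoate | C=C(COC(=O)OC(C)(C)C)C(=O)OC | starting material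
5 | methyl (4R)-4-hydroxy-2-methylidene-5-[(4R)-2,2,4-trimethyl-1,3-dioxolan-4-yl]pentanoate (hydroxy ester) | COC(=O)C(=C)C[C@@H](O)C[C@@]1(C)OC(C)(C)OC1 | intermediate
6 | (5R)-3-methylidene-5-{[(4R)-2,2,4-trimethyl-1,3-dioxolan-4-yl]methyl}oxolan-2-one | C=C1C[C@H](C[C@@]2(C)OC(C)(C)OC2)OC1=O | intermediate
7 | (5S)-3-bromo-3-(bromomethyl)-5-{[(4R)-2,2,4-trimethyl-1,3-dioxolan-4-yl]methyl}oxolan-2-one (dibromide, C3 epimers) | BrCC1(Br)C[C@H](C[C@@]2(C)OC(C)(C)OC2)OC1=O | intermediate
8 | (5S)-3-(bromomethyl)-5-{[(4R)-2,2,4-trimethyl-1,3-dioxolan-4-yl]methyl}furan-2(5H)-one | BrCC1=C[C@H](C[C@@]2(C)OC(C)(C)OC2)OC1=O | intermediate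
9 | (2Z)-3-methylpent-2-en-4-yn-1-ol | C#C/C(C)=C\CO | starting material
10 | (2Z)-3-methylpent-2-en-4-ynal | C#C/C(C)=C\C=O | intermediate
11 | (4S,5S)-4-[(1R,2Z)-1-hydroxy-3-methylpent-2-en-4-yn-1-yl]-3-methylidene-5-{[(4R)-2,2,4-trimethyl-1,3-dioxolan-4-yl]methyl}oxolan-2-one | C=C1C(=O)O[C@@H](C[C@@]2(C)OC(C)(C)OC2)[C@@H]1[C@H](O)/C=C(C)\C#C | intermediate
12 | (4R,5S)-4-[(1R,2Z)-1-{[tert-butyl(dimethyl)silyl]oxy}-3-methylpent-2-en-4-yn-1-yl]-3-methylidene-5-{[(4R)-2,2,4-trimethyl-1,3-dioxolan-4-yl]methyl}oxolan-2-one | C=C1C(=O)O[C@@H](C[C@@]2(C)OC(C)(C)OC2)[C@@H]1[C@H](O[Si](C)(C)C(C)(C)C)/C=C(C)\C#C | intermediate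
13 | (4R,5S)-4-[(1R,2Z)-1-{[tert-butyl(dimethyl)silyl]oxy}-3-methylpent-2-en-4-yn-1-yl]-5-[(2R)-2,3-dihydroxy-2-methylpropyl]-3-methylideneoxolan-2-one | C=C1C(=O)O[C@@H](C[C@@](C)(O)CO)[C@@H]1[C@H](O[Si](C)(C)C(C)(C)C)/C=C(C)\C#C | intermediate
14 | (4R,5S)-4-[(1R,2Z)-1-{[tert-butyl(dimethyl)silyl]oxy}-5-iodo-3-methylpent-2-en-4-yn-1-yl]-5-[(2R)-2,3-dihydroxy-2-methylpropyl]-3-methylideneoxolan-2-one | C=C1C(=O)O[C@@H](C[C@@](C)(O)CO)[C@@H]1[C@H](O[Si](C)(C)C(C)(C)C)/C=C(C)\C#CI | intermediate
15 | (2R)-3-{(2S,3R)-3-[(1R,2Z)-1-{[tert-butyl(dimethyl)silyl]oxy}-5-iodo-3-methylpent-2-en-4-yn-1-yl]-4-methylidene-5-oxooxolan-2-yl}-2-hydroxy-2-methylpropanal | C=C1C(=O)O[C@@H](C[C@@](C)(O)C=O)[C@@H]1[C@H](O[Si](C)(C)C(C)(C)C)/C=C(C)\C#CI | intermediate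
16 | ten-membered cycloalkyne diol (6R,7R,8S,10R; both C1 epimers): carbocycle C1–C10 with 1-OH; 10-OH; 10-Me; C2≡C3; (4Z)-C4(Me)=C5; 6-OTBS; trans-fused 8,12-α-methylene-γ-lactone | C=C1C(=O)O[C@H]2C[C@@](C)(O)C(O)C#C/C(C)=C\[C@@H](O[Si](C)(C)C(C)(C)C)[C@H]12 | intermediate
17 | cyclic α′-hydroxy ynone (6R,7R,8S,10R): as 16 with C1=O (hydroxy ynone) | C=C1C(=O)O[C@H]2C[C@@](C)(O)C(=O)C#C/C(C)=C\[C@@H](O[Si](C)(C)C(C)(C)C)[C@H]12 | intermediate
18 | macrocyclic furanone silyl ether (6R,7R,8S,10R): 6-O-TBS derivative of the tricyclic core of 22 | C=C1C(=O)O[C@H]2C[C@@]3(C)OC(=CC3=O)/C(C)=C\[C@@H](O[Si](C)(C)C(C)(C)C)[C@H]12 | intermediate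
19 | macrocyclic furanone alcohol: 6-hydroxy tricyclic core of 22 (same spatial arrangement; 6R,7S,8S,10R by the sequence rule) | C=C1C(=O)O[C@H]2C[C@@]3(C)OC(=CC3=O)/C(C)=C\[C@@H](O)[C@H]12 | intermediate
20 | methyl (2S)-2-methyloxirane-2-carboxylate | COC(=O)[C@]1(C)CO1 | starting material
21 | potassium (2S)-2-methyloxirane-2-carboxylate | [K+].[O-]C(=O)[C@]1(C)CO1 | intermediate
22 | CNP0321429.1 (6R,7R,8S,10R; 2′S): 6-O-[(2S)-2-methyloxirane-2-carbonyl] ester of 19 | C=C1C(=O)O[C@H]2C[C@@]3(C)OC(=CC3=O)/C(C)=C\[C@@H](OC(=O)[C@]3(C)CO3)[C@H]12 | target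

Total step count: 15. Longest linear sequence: 13 steps (steps 1–4, 6–13 and 15).

Steps most likely to fail

1. Step 11. The ring closure may lose to intermolecular coupling, to simple reduction of the iodoalkyne, or to the strain of the ten-membered cycloalkyne. The fallback closes the carbocycle without an alkyne by an aldol addition, and the furanone is still the last ring to be closed. It sets out from 13 and comes back at 18. Gold-catalysed Markovnikov hydration of the terminal alkyne of 13 (Ph3PAuNTf2, H2O, dioxane) would give the (Z)-methyl enone diol F1. Parikh–Doering oxidation would then give the keto aldehyde F2, in which the aldehyde has no α-hydrogen and the ketone can enolise only at its methyl group. A boron-mediated intramolecular aldol addition (Cy2BCl, Et3N, high dilution) would close the ten-membered ring as the β-hydroxy ketone F3. Dess–Martin oxidation would give the α′-hydroxy 1,3-diketone F4, and TsOH (cat.) would cyclodehydrate it to 18.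

2. Step 6. The simple diastereoselection at C6 may be poor or opposite, and the Z enal may partly isomerise on the metal salts. The fallback sets C6 by reagent-controlled reduction instead of by the allylation; it sets out from 11 obtained as a C6 epimer mixture and comes back at 11. Dess–Martin oxidation would give the enynone F5, and an oxazaborolidine-catalysed reduction (CBS catalyst antipode chosen for the 6R carbinol, catecholborane, −78 °C) would return 11. Both operations are non-basic, so that C7 is not enolised and the exocyclic alkene does not migrate.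

3. Step 3. Enantiofacial control at C8 may be insufficient or reversed, or dehydrogenation of the β-branched alcohol may be slow. The fallback works at the aldehyde oxidation level by asymmetric allylboration; it sets out from 3 and comes back at 6. Parikh–Doering oxidation of 3 would give the aldehyde F6. Allylboration with methyl 2-[(4,4,5,5-tetramethyl-1,3,2-dioxaborolan-2-yl)methyl]prop-2-enoate under a chiral phosphoric acid catalyst would give hydroxy ester 5, now isolated, and TsOH (cat.) would lactonise 5 to 6.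

Further compounds
F1 | step 11 | (4R,5S)-4-[(1R,2Z)-1-{[tert-butyl(dimethyl)silyl]oxy}-3-methyl-4-oxopent-2-en-1-yl]-5-[(2R)-2,3-dihydroxy-2-methylpropyl]-3-methylideneoxolan-2-one | C=C1C(=O)O[C@@H](C[C@@](C)(O)CO)[C@@H]1[C@H](O[Si](C)(C)C(C)(C)C)/C=C(C)\C(C)=O
F2 | step 11 | (2R)-3-{(2S,3R)-3-[(1R,2Z)-1-{[tert-butyl(dimethyl)silyl]oxy}-3-methyl-4-oxopent-2-en-1-yl]-4-methylidene-5-oxooxolan-2-yl}-2-hydroxy-2-methylpropanal | C=C1C(=O)O[C@@H](C[C@@](C)(O)C=O)[C@@H]1[C@H](O[Si](C)(C)C(C)(C)C)/C=C(C)\C(C)=O
F3 | step 11 | ten-membered β-hydroxy ketone: carbocycle C1–C10 with 1-OH (both epimers); C2H2; C3=O; (4Z)-C4(Me)=C5; 6-OTBS; 10-OH; 10-Me; trans-fused 8,12-α-methylene-γ-lactone | C=C1C(=O)O[C@H]2C[C@@](C)(O)C(O)CC(=O)/C(C)=C\[C@@H](O[Si](C)(C)C(C)(C)C)[C@H]12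
F4 | step 11 | ten-membered α′-hydroxy 1,3-diketone: as F3 with C1=O | C=C1C(=O)O[C@H]2C[C@@](C)(O)C(=O)CC(=O)/C(C)=C\[C@@H](O[Si](C)(C)C(C)(C)C)[C@H]12
F5 | step 6 | (4R,5S)-3-methylidene-4-[(2Z)-3-methylpent-2-en-4-ynoyl]-5-{[(4R)-2,2,4-trimethyl-1,3-dioxolan-4-yl]methyl}oxolan-2-one | C=C1C(=O)O[C@@H](C[C@@]2(C)OC(C)(C)OC2)[C@@H]1C(=O)/C=C(C)\C#C
F6 | step 3 | 2-[(4R)-2,2,4-trimethyl-1,3-dioxolan-4-yl]acetaldehyde | O=CC[C@@]1(C)OC(C)(C)OC1
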